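Start from one ratio: divide the target in dawn by the target in winter at the same hour, and hold it against the factor 2.14 between their partner charges.

all flasks: substrate 0.020 M

| charge | partner | remark | time |
|---|---|---|---|
| winter | 0.56 equiv | run made earlier |  |
| dawn | 1.2 equiv | run made earlier |  |
| red | 2.00 equiv |  | 30 h |
| amber | 0.800 equiv |  | 30 h |

- winter (time / h: target / %): 5.00: 3.7; 10.0: 7.2; 15.0: 12.7; 20.0: 18.2
- dawn (time / h: target / %): 5.00: 3.4; 10.0: 14.5; 15.0: 20.7; 20.0: 26.5

(each reading ± 1 percentage point)

- amounts and yields of target count crystals too
- given per volume of solution although it is solid: crystals
- the numbers in the tables scatter with a standard deviation of 1 percentage point
- steps that have been proposed: partner + intermediate -> target; substrate -> intermediate; crystals <-> target; partner + target -> over-reaction product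

- which of the two there is more of at the end, red (target / over-reaction product)
- which of the two there is more of at the end, amber (target / over-reaction product)
- final target, as a percentage of the substrate charged, in red
- final target, as a percentage of the substrate charged, in amber

First ask whether extra partner pays at all. Leave out the readings at 5.00 h, which lie too near the scatter to divide, and read the ratio at 10.0 h: it is 2.01 against 2.14, so early on target follows [partner] closely.

Next ask whether that lasts. At 20.0 h the ratio reads 1.46, so the extra partner is returning less, which suggests that partner is also spending itself on target.

Then ask when the return ends. Draw a straight line through these two ratios and see where it reaches one: at 28.2 h. Call this the break-even time, the hour at which the flask with more partner holds no more target than the flask with less. It is a rough reading, given the scatter of 1 percentage point.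

The asked 30 h lies later than that. So my own reckoning puts red, with 2.00 equiv of partner, below amber in target. It compares flasks, so it does not by itself set target against over-reaction product within one flask.

The forecast differs: 40% in red, 31% in amber, and target ahead in both, on the ground that “Dawn shows no strong loss of target”.

The flasks give 26.1% of target in red, against 41.3% of over-reaction product, and 29.0% of target in amber, against 12.2%.

    partner + intermediate → target (k = 3.90 M⁻¹ h⁻¹)
    substrate → intermediate (k = 0.0650 h⁻¹)
    crystals ⇌ target, rate k3*(cs3 - [target]) while solid is left; crystals form when [target] > cs3 (solubility = 4.50 mM, k = 5.90 h⁻¹)
    partner + target → over-reaction product (k = 3.10 M⁻¹ h⁻¹)

Red ends at 26.1% of target and amber at 29.0%, the order that a break-even time of 28.2 h pointed to. The main reason for red's figure is the path from partner + target to over-reaction product: take that step away from red and target ends at 71.2% instead of 26.1%.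

Both partner steps are second order, so dilution stretches their clock. Take amber's recipe at 0.0080 M: break-even moves to about 70.4 h, later than 30 h, so expect that flask to stop on the early side of break-even, at a stage of its stretched clock where the step to over-reaction product is still lagging. That neighbour gives 22.0% of target against 4.53% of over-reaction product, with 59.3% standing as intermediate.

(Readings and results were generated by integration on assumed constants, and the scatter is random.)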